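## Retrosynthetic overview

1. Target ⇒ (global desilylation, reduction of three C9 esters) ⇒ tris-ester ⇒ two invertive SN2 etherifications at the two phenols of (+)-syringaresinol. The left erythro unit comes from a D-tartrate-derived α-nosylate (one inversion). The right threo unit comes from an L-tartrate-derived α-bromide (two inversions) that already carries the outer erythro unit (one inversion).
2. Each guaiacylglycerate unit ⇒ tartrate acetonide half-ester + aryl iodide. The C7–aryl bond is made by Ni-electrocatalytic decarboxylative arylation, trans to the bought neighbouring centre.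
3. (+)-Syringaresinol ⇒ furofuran diacid + syringyl iodide by a twofold electrochemical decarboxylative arylation; the diacid ⇒ (+)-sesamin by ozonolytic removal of both piperonyl rings (an "aryl swap").
4. Rings: the 3,7-dioxabicyclo[3.3.0]octane is bought intact in sesamin and never opened. The only other rings are the temporary dioxolanes of the tartrate units, opened after arylation.

Assumption: commercial (+)-sesamin is the natural (1S,3aR,4S,6aR) enantiomer, and 4-iodo-2-methoxyphenol and 4-iodo-2,6-dimethoxyphenol are bought as catalogue compounds.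

Abbreviations: TBS = tert-butyldimethylsilyl; TIPS = triisopropylsilyl; Ns = 4-nitrobenzenesulfonyl; NHPI = N-hydroxyphthalimide; DIC = N,N′-diisopropylcarbodiimide; TBAF = tetrabutylammonium fluoride; RVC = reticulated vitreous carbon; NMP = N-methylpyrrolidone. Lignan locants: C7 = benzylic carbinol carbon, C8 = aryloxy-bearing carbon, C9 = CH2OH carbon of a glycerol unit.

## Route

Step 1
Reactants: 1 (+)-sesamin
Product: 2 (1S,3aR,4S,6aR)-tetrahydro-1H,3H-furo[3,4-c]furan-1,4-dicarboxylic acid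
Conditions: O3, AcOH/EtOAc/H2O, 0 °C; then 30% H2O2, 40 °C
Reagents that add atoms: ozone, [O-][O+]=O; hydrogen peroxide, OO
Why: Exhaustive ozonolysis with oxidative work-up (arene degradation to a carboxylic acid) should consume the electron-rich methylenedioxyphenyl rings much faster than ether C–H bonds and leave only each ipso carbon as CO2H, so the four ring stereocentres of sesamin are carried over untouched.

Step 2
Reactants: 3 4-iodo-2,6-dimethoxyphenol
Product: 4 tert-butyl(4-iodo-2,6-dimethoxyphenoxy)dimethylsilane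
Conditions: TBSCl, imidazole, DMF, rt
Reagents that add atoms: tert-butyldimethylsilyl chloride, CC(C)(C)[Si](C)(C)Cl
Why: Imidazole-promoted silyl ether formation masks the acidic phenol for the reductive nickel step; no stereocentre is involved.

Step 3
Reactants: 2 furofuran diacid; 4 TBS-protected syringyl iodide (4 equiv)
Product: 6 (+)-syringaresinol bis(TBS) ether, via bis(N-acyloxyphthalimide) ester 5 (not isolated)
Conditions: NHPI (2.2 equiv), DIC (2.2 equiv), 4-(dimethylamino)pyridine (cat.), THF, rt; concentrate; then 4, NiCl2·6H2O (40 mol%), 2,2′-bipyridine (40 mol%), AgNO3 (0.6 equiv), NMP, Mg anode/RVC cathode, constant current (12 mA), rt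
Reagents that add atoms: N-hydroxyphthalimide, O=C1N(O)C(=O)c2ccccc12 (its atoms stay in intermediate 5 only)
Why: Proposed new method: a twofold Ni-electrocatalytic decarboxylative arylation of a bis(α-alkoxy) redox-active diester on the cis-fused dioxabicyclo[3.3.0]octane, in which cathodically generated low-valent nickel adds into the aryl iodide and reduces each N-acyloxyphthalimide, loss of CO2 gives the ring α-oxy radical, and the aryl–nickel species captures it on the convex face (anti to the C6 methylene on the neighbouring bridgehead) so that reductive elimination places both aryl groups exo, i.e. (1S,4S) as fixed by the bought bridgehead centres; the closest known reaction type is the silver-assisted Ni-electrocatalytic decarboxylative arylation of single tetrahydrofuran-2-carboxylic and tartrate-derived redox-active esters, which has not been shown twofold on a bicyclic lignan-derived diacid.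

Step 4
Reactants: 6 (+)-syringaresinol bis(TBS) ether
Product: 7 (+)-syringaresinol
Conditions: TBAF (2.4 equiv), AcOH (2.4 equiv), THF, 0 °C
Reagents that add atoms: none
Why: Buffered fluoride desilylation cleaves only the aryl silyl ethers and leaves the benzylic ethers of the furofuran and all four stereocentres untouched.

Step 5
Reactants: 8 dimethyl (4R,5R)-2,2-dimethyl-1,3-dioxolane-4,5-dicarboxylate (dimethyl 2,3-O-isopropylidene-L-tartrate)
Product: 9 (4R,5R)-5-(methoxycarbonyl)-2,2-dimethyl-1,3-dioxolane-4-carboxylic acid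
Conditions: KOH (1.0 equiv), MeOH, 0 °C → rt; then aq. HCl
Reagents that add atoms: potassium hydroxide, [K+].[OH-]
Why: Mono-saponification of the C2-symmetric diester with one equivalent of hydroxide stops at the half-ester because the carboxylate deactivates the second ester, and neither tartrate stereocentre is touched.

Step 6
Reactants: 10 4-iodo-2-methoxyphenol
Product: 11 (4-iodo-2-methoxyphenoxy)tri(propan-2-yl)silane
Conditions: TIPSCl, imidazole, DMF, rt
Reagents that add atoms: triisopropylsilyl chloride, CC(C)[Si](Cl)(C(C)C)C(C)C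
Why: Silyl ether formation gives a base-robust, fluoride-labile phenol protecting group that tolerates the reductive coupling and the later carbonate-mediated alkylations.

Step 7
Reactants: 9 L-tartrate half-ester (1.5 equiv); 11 TIPS-protected guaiacyl iodide
Product: 13 methyl (4R,5S)-5-[3-methoxy-4-(TIPS-oxy)phenyl]-2,2-dimethyl-1,3-dioxolane-4-carboxylate, via N-acyloxyphthalimide ester 12 (not isolated)
Conditions: NHPI, DIC, 4-(dimethylamino)pyridine (cat.), CH2Cl2, rt; concentrate; then 11, NiCl2·6H2O (20 mol%), 2,2′-bipyridine (20 mol%), AgNO3 (0.3 equiv), NMP, Mg anode/RVC cathode, constant current (12 mA), rt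
Reagents that add atoms: N-hydroxyphthalimide, O=C1N(O)C(=O)c2ccccc12 (its atoms stay in intermediate 12 only)
Why: Ni-electrocatalytic decarboxylative arylation (redox-active ester/aryl iodide cross-electrophile coupling) arylates the planar dioxolanyl radical trans to the neighbouring CO2Me, so the bought C4 centre sets the new benzylic centre as 5S (future C7 = S).

Step 8
Reactants: 13 L-series aryl dioxolane ester
Product: 14 methyl (2R,3S)-2,3-dihydroxy-3-[3-methoxy-4-(TIPS-oxy)phenyl]propanoate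
Conditions: AcOH/H2O (4:1), 60 °C
Reagents that add atoms: none
Why: Acid-catalysed acetal hydrolysis cleaves only the acetal-carbon C–O bonds, so the threo diol is released with both stereocentres intact and the aryl TIPS ether survives aqueous AcOH.

Step 9
Reactants: 14 L-series threo diol
Product: 16 methyl (2R,3S)-3-[3-methoxy-4-(TIPS-oxy)phenyl]-2-(Ns-oxy)-3-(TIPS-oxy)propanoate, via α-nosylate β-alcohol 15 (not isolated)
Conditions: NsCl (1.05 equiv), Et3N, CH2Cl2, 0 °C; then TIPSOTf, 2,6-lutidine, 0 °C → rt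
Reagents that add atoms: 4-nitrobenzenesulfonyl chloride, O=S(=O)(Cl)c1ccc(cc1)[N+](=O)[O-]; triisopropylsilyl triflate, CC(C)[Si](OS(=O)(=O)C(F)(F)F)(C(C)C)C(C)C
Why: The more acidic α-hydroxyl of a 2,3-dihydroxy ester is sulfonylated selectively (regioselective α-nosylation) and the benzylic hydroxyl is then silylated, both with retention because no C–O bond at a stereocentre is broken.

Step 10
Reactants: 13 L-series aryl dioxolane ester
Product: 17 methyl (4R,5S)-5-(4-hydroxy-3-methoxyphenyl)-2,2-dimethyl-1,3-dioxolane-4-carboxylate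
Conditions: TBAF (1.1 equiv), AcOH (1.1 equiv), THF, 0 °C
Reagents that add atoms: none
Why: Fluoride desilylation frees the guaiacyl phenol while the acetonide, the ester and both stereocentres are inert.

Step 11
Reactants: 17 dioxolane phenol (1.1 equiv); 16 outer-unit α-nosylate
Product: 18 methyl (4R,5S)-5-{3-methoxy-4-[(2S,3S)-1-methoxy-3-[3-methoxy-4-(TIPS-oxy)phenyl]-1-oxo-3-(TIPS-oxy)propan-2-yl]oxyphenyl}-2,2-dimethyl-1,3-dioxolane-4-carboxylate
Conditions: K2CO3 (1.5 equiv), DMF, 40 °C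
Reagents that add atoms: none
Why: Williamson-type SN2 displacement of the carbonyl-activated α-nosylate by the unhindered phenoxide proceeds with inversion, turning the threo (2R,3S) electrophile into the erythro (2S,3S) aryl ether of the outer unit.

Step 12
Reactants: 18 dimeric dioxolane ester
Product: 19 methyl (2R,3S)-2,3-dihydroxy-3-{3-methoxy-4-[(2S,3S)-1-methoxy-3-[3-methoxy-4-(TIPS-oxy)phenyl]-1-oxo-3-(TIPS-oxy)propan-2-yl]oxyphenyl}propanoate
Conditions: AcOH/H2O (4:1), 60 °C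
Reagents that add atoms: none
Why: Acetal hydrolysis as in step 8 frees the threo diol of the middle unit, and the secondary and aryl TIPS ethers are stable to aqueous AcOH.

Step 13
Reactants: 19 dimeric threo diol
Product: 21 methyl (2R,3S)-3-(TBS-oxy)-3-{3-methoxy-4-[(2S,3S)-1-methoxy-3-[3-methoxy-4-(TIPS-oxy)phenyl]-1-oxo-3-(TIPS-oxy)propan-2-yl]oxyphenyl}-2-(Ns-oxy)propanoate, via α-nosylate β-alcohol 20 (not isolated)
Conditions: NsCl (1.05 equiv), Et3N, CH2Cl2, 0 °C; then TBSOTf, 2,6-lutidine, 0 °C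
Reagents that add atoms: 4-nitrobenzenesulfonyl chloride, O=S(=O)(Cl)c1ccc(cc1)[N+](=O)[O-]; tert-butyldimethylsilyl triflate, CC(C)(C)[Si](C)(C)OS(=O)(=O)C(F)(F)F
Why: Regioselective α-nosylation followed by silylation of the benzylic hydroxyl, as in step 9, activates C8 and protects C7 with retention at both centres.

Step 14
Reactants: 21 dimeric α-nosylate
Product: 22 methyl (2S,3S)-2-bromo-3-(TBS-oxy)-3-{3-methoxy-4-[(2S,3S)-1-methoxy-3-[3-methoxy-4-(TIPS-oxy)phenyl]-1-oxo-3-(TIPS-oxy)propan-2-yl]oxyphenyl}propanoate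
Conditions: LiBr (1.2 equiv), 2-butanone, 40 °C
Reagents that add atoms: lithium bromide, [Li+].[Br-]
Why: Finkelstein-type SN2 displacement of the α-nosylate by bromide inverts C2 (2R → 2S), the first of the two inversions that give net retention for the threo unit, and near-stoichiometric bromide limits bromide–bromide exchange.

Step 15
Reactants: 23 dimethyl (4S,5S)-2,2-dimethyl-1,3-dioxolane-4,5-dicarboxylate (dimethyl 2,3-O-isopropylidene-D-tartrate)
Product: 24 (4S,5S)-5-(methoxycarbonyl)-2,2-dimethyl-1,3-dioxolane-4-carboxylic acid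
Conditions: KOH (1.0 equiv), MeOH, 0 °C → rt; then aq. HCl
Reagents that add atoms: potassium hydroxide, [K+].[OH-]
Why: Mono-saponification as in step 5, with no effect on the two D-tartrate stereocentres.

Step 16
Reactants: 24 D-tartrate half-ester (1.5 equiv); 11 TIPS-protected guaiacyl iodide
Product: 26 methyl (4S,5R)-5-[3-methoxy-4-(TIPS-oxy)phenyl]-2,2-dimethyl-1,3-dioxolane-4-carboxylate, via N-acyloxyphthalimide ester 25 (not isolated)
Conditions: NHPI, DIC, 4-(dimethylamino)pyridine (cat.), CH2Cl2, rt; concentrate; then 11, NiCl2·6H2O (20 mol%), 2,2′-bipyridine (20 mol%), AgNO3 (0.3 equiv), NMP, Mg anode/RVC cathode, constant current (12 mA), rt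
Reagents that add atoms: N-hydroxyphthalimide, O=C1N(O)C(=O)c2ccccc12 (its atoms stay in intermediate 25 only)
Why: The same Ni-electrocatalytic decarboxylative arylation as in step 7 places the aryl group trans to CO2Me, so the bought 4S centre sets the benzylic centre as 5R (future C7 = R).

Step 17
Reactants: 26 D-series aryl dioxolane ester
Product: 27 methyl (2S,3R)-2,3-dihydroxy-3-[3-methoxy-4-(TIPS-oxy)phenyl]propanoate
Conditions: AcOH/H2O (4:1), 60 °C
Reagents that add atoms: none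
Why: Acetal hydrolysis as in step 8 gives the threo diol without touching a stereocentre.

Step 18
Reactants: 27 D-series threo diol
Product: 29 methyl (2S,3R)-3-(TBS-oxy)-3-[3-methoxy-4-(TIPS-oxy)phenyl]-2-(Ns-oxy)propanoate, via α-nosylate β-alcohol 28 (not isolated)
Conditions: NsCl (1.05 equiv), Et3N, CH2Cl2, 0 °C; then TBSOTf, 2,6-lutidine, 0 °C
Reagents that add atoms: 4-nitrobenzenesulfonyl chloride, O=S(=O)(Cl)c1ccc(cc1)[N+](=O)[O-]; tert-butyldimethylsilyl triflate, CC(C)(C)[Si](C)(C)OS(=O)(=O)C(F)(F)F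
Why: Regioselective α-nosylation then silylation of the benzylic hydroxyl, as in step 9, with retention at both centres.

Step 19
Reactants: 7 (+)-syringaresinol (3 equiv); 29 left-unit α-nosylate
Product: 30 methyl (2R,3R)-2-{4-[(1S,3aR,4S,6aR)-4-(4-hydroxy-3,5-dimethoxyphenyl)tetrahydro-1H,3H-furo[3,4-c]furan-1-yl]-2,6-dimethoxyphenoxy}-3-[3-methoxy-4-(TIPS-oxy)phenyl]-3-(TBS-oxy)propanoate
Conditions: Cs2CO3 (1.2 equiv), DMF, 45 °C, Ar; excess 7 recovered
Reagents that add atoms: none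
Why: SN2 O-alkylation (Williamson) of one of the two homotopic phenols of C2-symmetric 7, used in excess to favour the mono-ether, displaces the α-nosylate with inversion and gives the erythro (2R,3R) aryl ether without involving the furofuran centres.

Step 20
Reactants: 30 left-arm mono-ether (1.3 equiv); 22 dimeric α-bromo ester
Product: 31 tris-ester: 30 in which the remaining syringyl OH carries the (2R,3S)-1-methoxy-1-oxo-3-(TBS-oxy)-3-arylpropan-2-yl group of 21 (aryl = 3-methoxy-4-[(2S,3S)-outer ester unit]oxyphenyl)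
Conditions: Cs2CO3 (1.5 equiv), DMF, 50 °C, Ar
Reagents that add atoms: none
Why: SN2 displacement of the α-bromo ester by the remaining syringyl phenoxide inverts C2 a second time (2S → 2R), so the middle unit keeps the tartrate configuration at both carbons and is threo.

Step 21
Reactants: 31 tris-ester
Product: 32 penta-silylated triol (three CO2Me reduced to CH2OH; left unit 7R,8S, middle unit 7S,8S, outer unit 7S,8R)
Conditions: LiBH4 (6 equiv), THF/MeOH (20:1), 0 °C → rt
Reagents that add atoms: none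
Why: Chemoselective borohydride reduction of the three activated α-aryloxy methyl esters gives the primary alcohols without cleaving silyl ethers or epimerising C8 (the C8 descriptors change only through CIP priority).

Step 22
Reactants: 32 penta-silylated triol
Product: 33 target compound CNP0316493.3
Conditions: TBAF (10 equiv), AcOH (5 equiv), THF, rt → 40 °C
Reagents that add atoms: none
Why: Global fluoride desilylation removes the three secondary and two aryl silyl ethers without breaking any C–O bond at a stereocentre, and the acetic acid buffer prevents quinone methide formation from the phenolic benzylic alcohols.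

## Compound list

1 | (+)-sesamin, 5,5′-[(1S,3aR,4S,6aR)-tetrahydro-1H,3H-furo[3,4-c]furan-1,4-diyl]bis(1,3-benzodioxole) | C1Oc2ccc(cc2O1)[C@H]1OC[C@H]2[C@@H]1CO[C@@H]2c1ccc2OCOc2c1 | starting material
2 | (1S,3aR,4S,6aR)-tetrahydro-1H,3H-furo[3,4-c]furan-1,4-dicarboxylic acid | OC(=O)[C@H]1OC[C@H]2[C@@H]1CO[C@@H]2C(=O)O | intermediate
3 | 4-iodo-2,6-dimethoxyphenol | COc1cc(I)cc(OC)c1O | starting material
4 | tert-butyl(4-iodo-2,6-dimethoxyphenoxy)dimethylsilane | COc1cc(I)cc(OC)c1O[Si](C)(C)C(C)(C)C | intermediate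
5 | bis(1,3-dioxoisoindolin-2-yl) (1S,3aR,4S,6aR)-tetrahydro-1H,3H-furo[3,4-c]furan-1,4-dicarboxylate | O=C(ON1C(=O)c2ccccc2C1=O)[C@H]1OC[C@H]2[C@@H]1CO[C@@H]2C(=O)ON1C(=O)c2ccccc2C1=O | intermediate (not isolated)
6 | (1S,3aR,4S,6aR)-1,4-bis[4-(TBS-oxy)-3,5-dimethoxyphenyl]tetrahydro-1H,3H-furo[3,4-c]furan | COc1cc(cc(OC)c1O[Si](C)(C)C(C)(C)C)[C@H]1OC[C@H]2[C@@H]1CO[C@@H]2c1cc(OC)c(O[Si](C)(C)C(C)(C)C)c(OC)c1 | intermediate
7 | (+)-syringaresinol, 4,4′-[(1S,3aR,4S,6aR)-tetrahydro-1H,3H-furo[3,4-c]furan-1,4-diyl]bis(2,6-dimethoxyphenol) | COc1cc(cc(OC)c1O)[C@H]1OC[C@H]2[C@@H]1CO[C@@H]2c1cc(OC)c(O)c(OC)c1 | intermediate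
8 | dimethyl (4R,5R)-2,2-dimethyl-1,3-dioxolane-4,5-dicarboxylate | COC(=O)[C@@H]1OC(C)(C)O[C@H]1C(=O)OC | starting material
9 | (4R,5R)-5-(methoxycarbonyl)-2,2-dimethyl-1,3-dioxolane-4-carboxylic acid | COC(=O)[C@@H]1OC(C)(C)O[C@H]1C(=O)O | intermediate
10 | 4-iodo-2-methoxyphenol | COc1cc(I)ccc1O | starting material
11 | (4-iodo-2-methoxyphenoxy)tri(propan-2-yl)silane | COc1cc(I)ccc1O[Si](C(C)C)(C(C)C)C(C)C | intermediate
12 | 4-(1,3-dioxoisoindolin-2-yl) 5-methyl (4R,5R)-2,2-dimethyl-1,3-dioxolane-4,5-dicarboxylate | COC(=O)[C@@H]1OC(C)(C)O[C@H]1C(=O)ON1C(=O)c2ccccc2C1=O | intermediate (not isolated)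
13 | methyl (4R,5S)-5-[3-methoxy-4-(TIPS-oxy)phenyl]-2,2-dimethyl-1,3-dioxolane-4-carboxylate | COC(=O)[C@@H]1OC(C)(C)O[C@H]1c1ccc(O[Si](C(C)C)(C(C)C)C(C)C)c(OC)c1 | intermediate
14 | methyl (2R,3S)-2,3-dihydroxy-3-[3-methoxy-4-(TIPS-oxy)phenyl]propanoate | COC(=O)[C@H](O)[C@@H](O)c1ccc(O[Si](C(C)C)(C(C)C)C(C)C)c(OC)c1 | intermediate
15 | methyl (2R,3S)-3-hydroxy-3-[3-methoxy-4-(TIPS-oxy)phenyl]-2-(Ns-oxy)propanoate | COC(=O)[C@H](OS(=O)(=O)c1ccc(cc1)[N+](=O)[O-])[C@@H](O)c1ccc(O[Si](C(C)C)(C(C)C)C(C)C)c(OC)c1 | intermediate (not isolated)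
16 | methyl (2R,3S)-3-[3-methoxy-4-(TIPS-oxy)phenyl]-2-(Ns-oxy)-3-(TIPS-oxy)propanoate | COC(=O)[C@H](OS(=O)(=O)c1ccc(cc1)[N+](=O)[O-])[C@@H](O[Si](C(C)C)(C(C)C)C(C)C)c1ccc(O[Si](C(C)C)(C(C)C)C(C)C)c(OC)c1 | intermediate
17 | methyl (4R,5S)-5-(4-hydroxy-3-methoxyphenyl)-2,2-dimethyl-1,3-dioxolane-4-carboxylate | COC(=O)[C@@H]1OC(C)(C)O[C@H]1c1ccc(O)c(OC)c1 | intermediate
18 | methyl (4R,5S)-5-{3-methoxy-4-[(2S,3S)-1-methoxy-3-[3-methoxy-4-(TIPS-oxy)phenyl]-1-oxo-3-(TIPS-oxy)propan-2-yl]oxyphenyl}-2,2-dimethyl-1,3-dioxolane-4-carboxylate | COC(=O)[C@@H]1OC(C)(C)O[C@H]1c1ccc(O[C@H](C(=O)OC)[C@@H](O[Si](C(C)C)(C(C)C)C(C)C)c2ccc(O[Si](C(C)C)(C(C)C)C(C)C)c(OC)c2)c(OC)c1 | intermediate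
19 | methyl (2R,3S)-2,3-dihydroxy-3-{3-methoxy-4-[(2S,3S)-1-methoxy-3-[3-methoxy-4-(TIPS-oxy)phenyl]-1-oxo-3-(TIPS-oxy)propan-2-yl]oxyphenyl}propanoate | COC(=O)[C@H](O)[C@@H](O)c1ccc(O[C@H](C(=O)OC)[C@@H](O[Si](C(C)C)(C(C)C)C(C)C)c2ccc(O[Si](C(C)C)(C(C)C)C(C)C)c(OC)c2)c(OC)c1 | intermediate
20 | methyl (2R,3S)-3-hydroxy-2-(Ns-oxy)-3-{aryl of 19}propanoate | COC(=O)[C@H](OS(=O)(=O)c1ccc(cc1)[N+](=O)[O-])[C@@H](O)c1ccc(O[C@H](C(=O)OC)[C@@H](O[Si](C(C)C)(C(C)C)C(C)C)c2ccc(O[Si](C(C)C)(C(C)C)C(C)C)c(OC)c2)c(OC)c1 | intermediate (not isolated)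
21 | methyl (2R,3S)-3-(TBS-oxy)-2-(Ns-oxy)-3-{aryl of 19}propanoate | COC(=O)[C@H](OS(=O)(=O)c1ccc(cc1)[N+](=O)[O-])[C@@H](O[Si](C)(C)C(C)(C)C)c1ccc(O[C@H](C(=O)OC)[C@@H](O[Si](C(C)C)(C(C)C)C(C)C)c2ccc(O[Si](C(C)C)(C(C)C)C(C)C)c(OC)c2)c(OC)c1 | intermediate
22 | methyl (2S,3S)-2-bromo-3-(TBS-oxy)-3-{aryl of 19}propanoate | COC(=O)[C@@H](Br)[C@@H](O[Si](C)(C)C(C)(C)C)c1ccc(O[C@H](C(=O)OC)[C@@H](O[Si](C(C)C)(C(C)C)C(C)C)c2ccc(O[Si](C(C)C)(C(C)C)C(C)C)c(OC)c2)c(OC)c1 | intermediate
23 | dimethyl (4S,5S)-2,2-dimethyl-1,3-dioxolane-4,5-dicarboxylate | COC(=O)[C@H]1OC(C)(C)O[C@@H]1C(=O)OC | starting material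
24 | (4S,5S)-5-(methoxycarbonyl)-2,2-dimethyl-1,3-dioxolane-4-carboxylic acid | COC(=O)[C@H]1OC(C)(C)O[C@@H]1C(=O)O | intermediate
25 | 4-(1,3-dioxoisoindolin-2-yl) 5-methyl (4S,5S)-2,2-dimethyl-1,3-dioxolane-4,5-dicarboxylate | COC(=O)[C@H]1OC(C)(C)O[C@@H]1C(=O)ON1C(=O)c2ccccc2C1=O | intermediate (not isolated)
26 | methyl (4S,5R)-5-[3-methoxy-4-(TIPS-oxy)phenyl]-2,2-dimethyl-1,3-dioxolane-4-carboxylate | COC(=O)[C@H]1OC(C)(C)O[C@@H]1c1ccc(O[Si](C(C)C)(C(C)C)C(C)C)c(OC)c1 | intermediate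
27 | methyl (2S,3R)-2,3-dihydroxy-3-[3-methoxy-4-(TIPS-oxy)phenyl]propanoate | COC(=O)[C@@H](O)[C@H](O)c1ccc(O[Si](C(C)C)(C(C)C)C(C)C)c(OC)c1 | intermediate
28 | methyl (2S,3R)-3-hydroxy-3-[3-methoxy-4-(TIPS-oxy)phenyl]-2-(Ns-oxy)propanoate | COC(=O)[C@@H](OS(=O)(=O)c1ccc(cc1)[N+](=O)[O-])[C@H](O)c1ccc(O[Si](C(C)C)(C(C)C)C(C)C)c(OC)c1 | intermediate (not isolated)
29 | methyl (2S,3R)-3-(TBS-oxy)-3-[3-methoxy-4-(TIPS-oxy)phenyl]-2-(Ns-oxy)propanoate | COC(=O)[C@@H](OS(=O)(=O)c1ccc(cc1)[N+](=O)[O-])[C@H](O[Si](C)(C)C(C)(C)C)c1ccc(O[Si](C(C)C)(C(C)C)C(C)C)c(OC)c1 | intermediate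
30 | methyl (2R,3R)-2-{4-[(1S,3aR,4S,6aR)-4-(4-hydroxy-3,5-dimethoxyphenyl)tetrahydro-1H,3H-furo[3,4-c]furan-1-yl]-2,6-dimethoxyphenoxy}-3-[3-methoxy-4-(TIPS-oxy)phenyl]-3-(TBS-oxy)propanoate | COC(=O)[C@H](Oc1c(OC)cc(cc1OC)[C@H]1OC[C@H]2[C@@H]1CO[C@@H]2c1cc(OC)c(O)c(OC)c1)[C@H](O[Si](C)(C)C(C)(C)C)c1ccc(O[Si](C(C)C)(C(C)C)C(C)C)c(OC)c1 | intermediate
31 | tris-ester: (+)-syringaresinol bis-ether carrying the left (2R,3R) ester unit of 30 on one ring and the (2R,3S) middle ester unit (C3 TBS ether) bearing the (2S,3S) outer ester unit on the other | COC(=O)[C@H](Oc1c(OC)cc(cc1OC)[C@H]1OC[C@H]2[C@@H]1CO[C@@H]2c1cc(OC)c(O[C@@H](C(=O)OC)[C@@H](O[Si](C)(C)C(C)(C)C)c2ccc(O[C@H](C(=O)OC)[C@@H](O[Si](C(C)C)(C(C)C)C(C)C)c3ccc(O[Si](C(C)C)(C(C)C)C(C)C)c(OC)c3)c(OC)c2)c(OC)c1)[C@H](O[Si](C)(C)C(C)(C)C)c1ccc(O[Si](C(C)C)(C(C)C)C(C)C)c(OC)c1 | intermediate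
32 | penta-silylated triol: 31 with all three CO2Me reduced to CH2OH (left unit 7R,8S; middle unit 7S,8S; outer unit 7S,8R) | OC[C@H](Oc1c(OC)cc(cc1OC)[C@H]1OC[C@H]2[C@@H]1CO[C@@H]2c1cc(OC)c(O[C@@H](CO)[C@@H](O[Si](C)(C)C(C)(C)C)c2ccc(O[C@H](CO)[C@@H](O[Si](C(C)C)(C(C)C)C(C)C)c3ccc(O[Si](C(C)C)(C(C)C)C(C)C)c(OC)c3)c(OC)c2)c(OC)c1)[C@H](O[Si](C)(C)C(C)(C)C)c1ccc(O[Si](C(C)C)(C(C)C)C(C)C)c(OC)c1 | intermediate
33 | CNP0316493.3: (+)-syringaresinol 4-O-[(7R,8S)-guaiacylglycerol-8-yl] 4′-O-{(7S,8S)-4-O-[(7S,8R)-guaiacylglycerol-8-yl]guaiacylglycerol-8-yl} diether | COc1cc([C@@H](O)[C@H](CO)Oc2c(OC)cc([C@H]3OC[C@H]4[C@@H]3CO[C@@H]4c3cc(OC)c(O[C@@H](CO)[C@@H](O)c4ccc(O[C@H](CO)[C@@H](O)c5ccc(O)c(OC)c5)c(OC)c4)c(OC)c3)cc2OC)ccc1O | target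

## Step count and risk

Total steps: 22. Longest linear sequence: 11 steps (steps 5, 7, 8, 9, 11, 12, 13, 14, 20, 21, 22; from 8 to 33).

The three steps most likely to fail:

Step 3 (the proposed new twofold decarboxylative arylation). Two radical couplings must both succeed and both must be exo-selective. The fallback uses known ionic chemistry, sets out from 2 and comes back at 7. Diacid 2 is decarboxylated oxidatively with Pb(OAc)4 (pyridine, THF, 60 °C; oxidative decarboxylation of α-alkoxy acids) to the anomeric mixture of (3aR,6aR)-tetrahydro-1H,3H-furo[3,4-c]furan-1,4-diyl diacetate F1. BF3·OEt2 (CH2Cl2, −40 °C) then ionises both acetates, and commercial 2,6-dimethoxyphenol attacks the oxocarbenium ions through its free para position (Friedel–Crafts C-arylation of a cyclic acetal) on the convex face. This gives (+)-syringaresinol 7 directly; any exo,endo epimer is removed by chromatography.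

Step 1 (ozonolytic degradation of both piperonyl rings). Ether α-C–H oxidation or incomplete ring cleavage could lower the yield. The fallback sets out from 1 and comes back at 2, and degrades the rings in two stages. Pb(OAc)4 (benzene, 50 °C) acetoxylates both methylenedioxy carbons to give 5,5′-[(1S,3aR,4S,6aR)-tetrahydro-1H,3H-furo[3,4-c]furan-1,4-diyl]bis(1,3-benzodioxol-2-yl) diacetate F2. Mild aqueous AcOH hydrolyses this orthoester to sesamin dicatechol F3. The catechol rings, now far more electron-rich than any ether C–H, are cleaved with catalytic RuCl3·xH2O and NaIO4 (MeCN/EtOAc/H2O, 0 °C) to diacid 2.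

Step 20 (hindered syringyl phenoxide on the α-bromo ester). Bromide–bromide exchange or elimination could erode the threo configuration before the second inversion takes place. The fallback sets out from 21 and comes back at 31, and replaces the halide relay by an oxygen relay. KNO2 with 18-crown-6 in DMF (Lattrell–Dax-type inversion) converts nosylate 21 into the nitrite ester methyl (2S,3S)-2-(nitrosooxy)-3-(TBS-oxy)-3-arylpropanoate F4 (aryl as in 21). Aqueous work-up hydrolyses it to the inverted alcohol methyl (2S,3S)-2-hydroxy-3-(TBS-oxy)-3-arylpropanoate F5. F5 is then coupled with phenol 30 under Mitsunobu conditions (PPh3, DIAD, toluene, 0 °C → rt), whose inversion delivers 31.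

Further compounds
F1 | step 3 | (3aR,6aR)-tetrahydro-1H,3H-furo[3,4-c]furan-1,4-diyl diacetate (anomer mixture) | CC(=O)OC1OC[C@H]2[C@@H]1COC2OC(C)=O
F2 | step 1 | 5,5′-[(1S,3aR,4S,6aR)-tetrahydro-1H,3H-furo[3,4-c]furan-1,4-diyl]bis(1,3-benzodioxol-2-yl) diacetate | CC(=O)OC1Oc2ccc(cc2O1)[C@H]1OC[C@H]2[C@@H]1CO[C@@H]2c1ccc2OC(OC(C)=O)Oc2c1
F3 | step 1 | sesamin dicatechol, 4,4′-[(1S,3aR,4S,6aR)-tetrahydro-1H,3H-furo[3,4-c]furan-1,4-diyl]dibenzene-1,2-diol | Oc1ccc(cc1O)[C@H]1OC[C@H]2[C@@H]1CO[C@@H]2c1ccc(O)c(O)c1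
F4 | step 20 | methyl (2S,3S)-2-(nitrosooxy)-3-(TBS-oxy)-3-{aryl of 21}propanoate | COC(=O)[C@@H](ON=O)[C@@H](O[Si](C)(C)C(C)(C)C)c1ccc(O[C@H](C(=O)OC)[C@@H](O[Si](C(C)C)(C(C)C)C(C)C)c2ccc(O[Si](C(C)C)(C(C)C)C(C)C)c(OC)c2)c(OC)c1
F5 | step 20 | methyl (2S,3S)-2-hydroxy-3-(TBS-oxy)-3-{aryl of 21}propanoate | COC(=O)[C@@H](O)[C@@H](O[Si](C)(C)C(C)(C)C)c1ccc(O[C@H](C(=O)OC)[C@@H](O[Si](C(C)C)(C(C)C)C(C)C)c2ccc(O[Si](C(C)C)(C(C)C)C(C)C)c(OC)c2)c(OC)c1
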